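## Retrosynthetic overview

- The last step cuts two Claisen-type C–C bonds at once, C4–C4a (ring C) and C6–C7 (ring A). Both rings come from one chain masked as a 4-alkoxy-6-methyl-3-prenyl-2-pyranone whose alkoxy group is the (S)-ArCH(O–)CH2CO2Me unit.
- Ring order in that flask: methoxide opens the pyranone, ring A closes (phloroglucinol ether), then ring C closes (chromanone). The prenyl group sits on pyranone C3, so it can only end up at C8.
- The C2–O1 bond is made by Mitsunobu inversion between 3-prenyl triacetic acid lactone and the (R)-β-hydroxy ester.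
- The stereocentre comes from Ru/BINAP hydrogenation of the aryl β-keto ester; the prenyl group from Pd-catalysed C3-allylation of triacetic acid lactone.

Assumption: (S)-BINAP is taken to give the (R)-carbinol (same facial sense as the standard β-keto ester model, the descriptor changing only because aryl outranks CH2CO2Me), to be confirmed by chiral HPLC; labels O1–C8a refer to flavanone numbering.

## Route

Step 1
Reactants: 1 4-hydroxy-6-methyl-2H-pyran-2-one (triacetic acid lactone); 2 3-methylbut-2-en-1-ol
Product: 3 4-hydroxy-6-methyl-3-(3-methylbut-2-en-1-yl)-2H-pyran-2-one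
Conditions: Pd(PPh3)4 (5 mol %), 1 (1.5 equiv), toluene, 85 °C
Reagents that add atoms: none
Why: Tsuji–Trost C-allylation in which the acidic pyranone (pKa about 5) lets zerovalent palladium ionise the allylic alcohol, the soft C3 nucleophile attacks the unsubstituted terminus of the 1,1-dimethyl-π-allyl complex to give the linear prenyl group, and any O-allyl product is re-ionised and funnelled to the C-allyl product.

Step 2
Reactants: 4 methyl 3-(4-methoxyphenyl)-3-oxopropanoate
Product: 5 methyl (3R)-3-hydroxy-3-(4-methoxyphenyl)propanoate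
Conditions: [RuCl(p-cymene)((S)-BINAP)]Cl (0.5 mol %), H2 (50 bar), MeOH/CH2Cl2, 50 °C
Reagents that add atoms: none
Why: Noyori asymmetric hydrogenation of a β-keto ester, in which the chelated keto ester receives hydride on one face and the (S)-ligand sets the (R)-carbinol centre.

Step 3
Reactants: 3 4-hydroxy-6-methyl-3-(3-methylbut-2-en-1-yl)-2H-pyran-2-one; 5 methyl (3R)-3-hydroxy-3-(4-methoxyphenyl)propanoate
Product: 6 methyl (3S)-3-(4-methoxyphenyl)-3-{[6-methyl-3-(3-methylbut-2-en-1-yl)-2-oxo-2H-pyran-4-yl]oxy}propanoate
Conditions: PPh3 (1.3 equiv), DIAD (1.3 equiv, added last), THF, −10 °C → rt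
Reagents that add atoms: none
Why: Mitsunobu etherification in which the vinylogous acid 3 (C3 blocked by prenyl, so it reacts at O4) displaces the activated alcohol by SN2 with inversion, turning (R)-5 into the (S)-ether that already has the C2 configuration of the target.

Step 4
Reactants: 6 methyl (3S)-3-(4-methoxyphenyl)-3-{[6-methyl-3-(3-methylbut-2-en-1-yl)-2-oxo-2H-pyran-4-yl]oxy}propanoate
Product: 9 (2S)-5,7-dihydroxy-2-(4-methoxyphenyl)-8-(3-methylbut-2-en-1-yl)-2,3-dihydro-4H-chromen-4-one, via ring-opened keto diester 7 (not isolated), via phloroglucinol ether ester 8 (not isolated)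
Conditions: Mg(OMe)2 (3 equiv), MeOH/THF, 20 → 55 °C; then cold 1 M HCl to pH 4
Reagents that add atoms: none
Why: Proposed new method: methoxide opens the lactone to the (E)-keto diester 7, its methyl ketone enolate closes ring A by Claisen condensation on the cis-placed acrylate ester to give bisphenoxide 8, and the magnesium phenoxide then delivers the tethered ester to its ortho carbon C4a (the only ring carbon in reach, C8 carrying the prenyl group) in a six-membered Dieckmann-type closure of ring C; no bond at C2 is touched so the (S) centre of 6 is carried over, and the product is held as the magnesium 5-oxido-4-keto chelate, in which C3–H is not acidified, until the cold quench; the closest known reaction types are alkoxide opening of 4-alkoxy-6-methyl-2-pyranones, Claisen cyclisation of 5-oxohexanoates to cyclohexane-1,3-diones, Claisen cyclisation of 3,5,7-triketo esters to acylphloroglucinols, and ortho C-acylation of magnesium phenoxides.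

## Compound list

1 | 4-hydroxy-6-methyl-2H-pyran-2-one (triacetic acid lactone) | CC1=CC(O)=CC(=O)O1 | starting material
2 | 3-methylbut-2-en-1-ol (prenyl alcohol) | CC(C)=CCO | starting material
3 | 4-hydroxy-6-methyl-3-(3-methylbut-2-en-1-yl)-2H-pyran-2-one | CC1=CC(O)=C(CC=C(C)C)C(=O)O1 | intermediate
4 | methyl 3-(4-methoxyphenyl)-3-oxopropanoate | COC(=O)CC(=O)c1ccc(OC)cc1 | starting material
5 | methyl (3R)-3-hydroxy-3-(4-methoxyphenyl)propanoate | COC(=O)C[C@@H](O)c1ccc(OC)cc1 | intermediate
6 | methyl (3S)-3-(4-methoxyphenyl)-3-{[6-methyl-3-(3-methylbut-2-en-1-yl)-2-oxo-2H-pyran-4-yl]oxy}propanoate | COC(=O)C[C@H](OC1=C(CC=C(C)C)C(=O)OC(C)=C1)c1ccc(OC)cc1 | intermediate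
7 | ring-opened keto diester, methyl (2E)-3-{[(1S)-3-methoxy-1-(4-methoxyphenyl)-3-oxopropyl]oxy}-2-(3-methylbut-2-en-1-yl)-5-oxohex-2-enoate | COC(=O)C[C@H](O/C(CC(C)=O)=C(\CC=C(C)C)C(=O)OC)c1ccc(OC)cc1 | intermediate
8 | phloroglucinol ether ester, methyl (3S)-3-[3,5-dihydroxy-2-(3-methylbut-2-en-1-yl)phenoxy]-3-(4-methoxyphenyl)propanoate | COC(=O)C[C@H](Oc1cc(O)cc(O)c1CC=C(C)C)c1ccc(OC)cc1 | intermediate
9 | (2S)-5,7-dihydroxy-2-(4-methoxyphenyl)-8-(3-methylbut-2-en-1-yl)-2,3-dihydro-4H-chromen-4-one | COc1ccc([C@@H]2CC(=O)c3c(O)cc(O)c(CC=C(C)C)c3O2)cc1 | target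

## Step count and risks

Total steps: 4. Longest linear sequence: 3 (step 1 or step 2, then steps 3 and 4).

**Step 4 (most likely to fail).** Four things can go wrong:
- E1cB loss of the pyranonyloxy group from the position β to the ester, giving methyl 4-methoxycinnamate and 3.
- Methoxide exchange at the enol ether carbon.
- The sequence stopping at 8.
- Base-induced flavanone/chalcone equilibration, which would erode the ee and scramble 8- versus 6-prenyl.

Fallback, setting out from 6 and returning at 9: treat 6 with NaOMe (1.2 equiv) in MeOH at 20 °C, where the sodium phenoxide lacks the magnesium template and the sequence stops after ring A, and isolate 8. Saponify with LiOH in THF/water at 0 °C to (3S)-3-[3,5-dihydroxy-2-(3-methylbut-2-en-1-yl)phenoxy]-3-(4-methoxyphenyl)propanoic acid F1. Close ring C by intramolecular Friedel–Crafts acylation through the mixed anhydride ((CF3CO)2O, 2,6-di-tert-butylpyridine, CH2Cl2, −20 → 0 °C, then NaHCO3/MeOH to cleave aryl trifluoroacetates). This gives 9 under non-basic conditions in which the flavanone cannot open.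

**Step 3.** The activated p-methoxybenzylic β-hydroxy ester can eliminate to the cinnamate, ionise (loss of ee), or alkylate the lactone carbonyl oxygen instead of O4.

Fallback, setting out from 3 and returning at 6: form the C8a–O1 bond instead of the C2–O1 bond, so the stereocentre is never an electrophile. Convert 3 with PBr3/DMF into 4-bromo-6-methyl-3-(3-methylbut-2-en-1-yl)-2H-pyran-2-one F2. Make the mirror-image alcohol methyl (3S)-3-hydroxy-3-(4-methoxyphenyl)propanoate F3 from 4 with [RuCl(p-cymene)((R)-BINAP)]Cl and H2. Deprotonate F3 with NaH in THF at −20 °C and add F2; addition–elimination at C4 of the vinylogous acyl bromide gives 6 with retention at carbon.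

**Step 1.** Double allylation at C3, O-allylation, or the branched (1,1-dimethylallyl) isomer can lower the yield of 3.

Fallback, setting out from 1 and returning at 3: O-alkylate 1 with prenyl bromide (K2CO3, acetone) to 6-methyl-4-[(3-methylbut-2-en-1-yl)oxy]-2H-pyran-2-one F4. Then treat F4 with Pd(PPh3)4 in THF at 50 °C. Ionisation to the pyranonate/π-prenyl-palladium ion pair and recombination at C3 through the unsubstituted terminus gives 3 with built-in 1:1 stoichiometry, and gives the linear prenyl group, unlike a thermal Claisen rearrangement.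

## Further compounds

F1 | step 4 | (3S)-3-[3,5-dihydroxy-2-(3-methylbut-2-en-1-yl)phenoxy]-3-(4-methoxyphenyl)propanoic acid | OC(=O)C[C@H](Oc1cc(O)cc(O)c1CC=C(C)C)c1ccc(OC)cc1
F2 | step 3 | 4-bromo-6-methyl-3-(3-methylbut-2-en-1-yl)-2H-pyran-2-one | CC1=CC(Br)=C(CC=C(C)C)C(=O)O1
F3 | step 3 | methyl (3S)-3-hydroxy-3-(4-methoxyphenyl)propanoate | COC(=O)C[C@H](O)c1ccc(OC)cc1
F4 | step 1 | 6-methyl-4-[(3-methylbut-2-en-1-yl)oxy]-2H-pyran-2-one | CC1=CC(OCC=C(C)C)=CC(=O)O1
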